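The clerodane decalin is derived from the labdane-type decalin of (+)-sclareolide by a single cationic backbone rearrangement. Ionisation of an 8α,9α-epoxide at C9 sends the C10 methyl to C9, H5 to C10 and the axial C4 methyl to C5, so that the C9–C20 and C5–C19 bonds and three stereocentres arise in one operation without ring closure. The step exploits the two β-methyls C19 (on C5) and C20 (on C9), 1,3-diaxial across ring B and anti to H10 at the fusion of rings A and B, together with the C4 methylene. Its precursor is the 8α,9α-epoxy homodrimanyl pivalate; ring oxygenation and the lactone side chain follow by directed, chemoselective steps.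

Key step: step 5

Remark: clerodane numbering is used from compound 7 onward (side chain C11–C16, C17 on C8, C18 on C4, C19 on C5, C20 on C9) and labdane numbering before it; β is the face of C19 and C20, α the face of H10; tigloyl is (E)-2-methylbut-2-enoyl.
Remark: an α-epoxide in 6 and migrations on the β face give 19β, 20β and 10α-H in 7, which matches C5, C9 and C10 of the target, so these structures are used unchanged. The C12 oxygen stays a pivalate through the rearrangement, because a free or silylated oxygen could capture the C10 cation as a cyclic ether. The 8α-hydroxyl is kept until step 11, because it directs step 8 and keeps C8 saturated during the radical step 7.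

Step 1
Reactants: 1 (+)-sclareolide
Product: 2 13,14,15,16-tetranorlabdane-8α,12-diol
Conditions: LiAlH4, THF, 0 °C to rt
Reagents that add atoms: none
Why: LiAlH4 reduction of the γ-lactone gives the primary C12 alcohol and the tertiary 8α-alcohol, with all four stereocentres of sclareolide untouched.

Step 2
Reactants: 2 13,14,15,16-tetranorlabdane-8α,12-diol; 3 pivaloyl chloride
Product: 4 8α-hydroxy-13,14,15,16-tetranorlabdan-12-yl pivalate
Conditions: pyridine, DMAP (cat.), CH2Cl2, 0 °C
Reagents that add atoms: none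
Why: Acylation with the bulky acid chloride is selective for the primary alcohol over the hindered tertiary one (chemoselective esterification), and the pivalate is chosen because it should not take part in the later cation chemistry.

Step 3
Reactants: 4 8α-hydroxy-13,14,15,16-tetranorlabdan-12-yl pivalate
Product: 5 13,14,15,16-tetranorlabd-8(9)-en-12-yl pivalate
Conditions: TsOH·H2O (cat.), toluene, 80 °C
Reagents that add atoms: none
Why: Acid-catalysed E1 dehydration under equilibrating conditions should convert the tertiary alcohol through the isomeric alkenes into the most substituted, tetrasubstituted C8–C9 alkene (dehydration with acid-mediated alkene isomerisation).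

Step 4
Reactants: 5 13,14,15,16-tetranorlabd-8(9)-en-12-yl pivalate
Product: 6 8α,9α-epoxy-13,14,15,16-tetranorlabdan-12-yl pivalate
Conditions: mCPBA, NaHCO3, CH2Cl2, 0 °C
Reagents that add atoms: mCPBA, O=C(OO)c1cccc(Cl)c1
Why: Prilezhaev epoxidation of the electron-rich tetrasubstituted alkene should take place on the α face, opposite the axial C10 methyl, so that the C9–O bond lies antiperiplanar to that methyl.

Step 5
Reactants: 6 8α,9α-epoxy-13,14,15,16-tetranorlabdan-12-yl pivalate
Product: 7 8α-hydroxy-13,14,15,16-tetranorclerod-4(18)-en-12-yl pivalate (19β-methyl on C5; 20β-methyl on C9; 10α-H; 17β-methyl on C8)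
Conditions: BF3·OEt2 (0.3 equiv), CH2Cl2, −78 to −30 °C; Et3N quench
Reagents that add atoms: none
Why: Proposed new method: BF3 activates the epoxide oxygen and the C9–O bond ionises with participation of the antiperiplanar axial C10 methyl, which shifts to C9; the C10 cation then accepts the axial H5, the C5 cation accepts the axial C4 methyl, and the C4 cation loses a C18 proton to the 8-alkoxyborate, which regenerates the Lewis acid and leaves the 8α-hydroxyl. The closest known reaction type is the Lewis-acid backbone (Wagner–Meerwein) rearrangement of labdane and drimane 8,9-epoxides and 8-cations, which ends after the first methyl shift, together with the Westphalen rearrangement. No ring is closed, since the C9–C20 and C5–C19 bonds arise by 1,2-shifts within the intact decalin. C9, C10 and C5 are each set by a suprafacial shift anti to the preceding one, so the sclareolide configuration is relayed to β-C20, α-H10 and β-C19, while C8 keeps the epoxide configuration. The step needs ionisation at C9 instead of C8, migration instead of early proton loss or semipinacol ring contraction, and terminal proton loss from C18; the trans-diaxial alignment of the three migrating groups in the rigid chair–chair epoxide, the non-participating pivalate and low temperature with substoichiometric acid support the first two, whereas the choice between C18 and C3 in the last proton loss is not secured by the substrate.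

Step 6
Reactants: 7 8α-hydroxy-13,14,15,16-tetranorclerod-4(18)-en-12-yl pivalate
Product: 8 13,14,15,16-tetranorclerod-4(18)-ene-8α,12-diol
Conditions: LiAlH4, THF, 0 °C
Reagents that add atoms: none
Why: Hydride cleavage of the pivalate (ester reduction) frees the C12 alcohol needed as the radical handle, while the tertiary alcohol and the C4 methylene are inert to LiAlH4.

Step 7
Reactants: 8 13,14,15,16-tetranorclerod-4(18)-ene-8α,12-diol
Product: 10 13,14,15,16-tetranorcleroda-1(10),4(18)-diene-8α,12-diol, via C12 nitrite ester 9 (not isolated)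
Conditions: t-BuONO, CH2Cl2, rt, dark; concentrate; then hν (λ > 300 nm), Cu(OAc)2, pyridine, benzene, rt
Reagents that add atoms: none
Why: Trans-nitrosation selects the primary alcohol, photolysis of the nitrite gives the C12 alkoxy radical, 1,5-hydrogen transfer (Barton-type, six-membered transition state) removes the tertiary axial H10, and divalent copper oxidises the C10 radical to an alkene that can only form toward C1 because C5 and C9 are quaternary (alkoxy-radical remote desaturation).

Step 8
Reactants: 10 13,14,15,16-tetranorcleroda-1(10),4(18)-diene-8α,12-diol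
Product: 11 1α,10α-epoxy-13,14,15,16-tetranorclerod-4(18)-ene-8α,12-diol
Conditions: VO(acac)2 (cat.), t-BuOOH, CH2Cl2, 0 °C
Reagents that add atoms: tert-butyl hydroperoxide, CC(C)(C)OO
Why: Vanadium-catalysed hydroxyl-directed epoxidation should be delivered by the homoallylic axial 8α-hydroxyl, assisted by the C12 hydroxyl, to the α face of the C1–C10 alkene, which is also the face opposite C19 and C20, and it should not touch the undirected C4 methylene.

Step 9
Reactants: 11 1α,10α-epoxy-13,14,15,16-tetranorclerod-4(18)-ene-8α,12-diol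
Product: 12 13,14,15,16-tetranorclerod-4(18)-ene-1α,8α,12-triol (10α-H)
Conditions: Cp2TiCl2 (20 mol %), Mn, 2,4,6-collidine·HCl, 1,4-cyclohexadiene, THF, rt
Reagents that add atoms: none
Why: Titanocene-mediated reductive epoxide opening (Nugent–RajanBabu reaction) breaks the C10–O bond to the tertiary radical, keeps the C1–O bond with its α configuration, and hydrogen-atom transfer from cyclohexadiene should reach C10 from the α face, away from the flanking β-axial C19 and C20, to give the trans-fused 10α-H.

Step 10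
Reactants: 12 13,14,15,16-tetranorclerod-4(18)-ene-1α,8α,12-triol
Product: 13 1α,12-bis(triethylsilyloxy)-13,14,15,16-tetranorclerod-4(18)-en-8α-ol
Conditions: Et3SiCl, imidazole, DMF, 0 °C to rt
Reagents that add atoms: chlorotriethylsilane, CC[Si](Cl)(CC)CC
Why: Silyl ether formation with the chloride and imidazole protects the primary and the secondary alcohol and leaves the hindered tertiary 8α-alcohol free for the elimination.

Step 11
Reactants: 13 1α,12-bis(triethylsilyloxy)-13,14,15,16-tetranorclerod-4(18)-en-8α-ol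
Product: 14 1α,12-bis(triethylsilyloxy)-13,14,15,16-tetranorcleroda-4(18),7-diene
Conditions: SOCl2, pyridine, CH2Cl2, −40 to 0 °C
Reagents that add atoms: none
Why: Dehydration through the chlorosulfite in pyridine is an anti elimination of the axial 8α-oxygen with the axial 7β-hydrogen and should therefore favour the trisubstituted C7–C8 alkene over the C8 methylene isomer.

Step 12
Reactants: 14 1α,12-bis(triethylsilyloxy)-13,14,15,16-tetranorcleroda-4(18),7-diene
Product: 15 1α-(triethylsilyloxy)-13,14,15,16-tetranorcleroda-4(18),7-dien-12-al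
Conditions: (COCl)2, DMSO, CH2Cl2, −78 to −30 °C; then Et3N
Reagents that add atoms: none
Why: Under Swern conditions a primary triethylsilyl ether is cleaved by the chlorosulfonium salt and oxidised directly to the aldehyde, while the hindered secondary silyl ether at C1 should be retained (Swern oxidation of a primary silyl ether).

Step 13
Reactants: 16 methyl bis(2,2,2-trifluoroethyl)phosphonoacetate; 17 tert-butyl bromoacetate
Product: 18 4-tert-butyl 1-methyl 2-[bis(2,2,2-trifluoroethoxy)phosphoryl]butanedioate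
Conditions: NaH, THF, 0 °C to rt
Reagents that add atoms: none
Why: C-Alkylation of the sodium salt of the phosphonoacetate with the α-bromo ester attaches the future C14–C15 arm to the olefination reagent (enolate alkylation).

Step 14
Reactants: 15 1α-(triethylsilyloxy)-13,14,15,16-tetranorcleroda-4(18),7-dien-12-al; 18 4-tert-butyl 1-methyl 2-[bis(2,2,2-trifluoroethoxy)phosphoryl]butanedioate
Product: 19 15-tert-butyl 16-methyl (12Z)-1α-(triethylsilyloxy)cleroda-4(18),7,12-triene-15,16-dioate
Conditions: KN(SiMe3)2, 18-crown-6, THF, −78 °C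
Reagents that add atoms: none
Why: The Still–Gennari variant of the Horner–Wadsworth–Emmons reaction is kinetically Z-selective, which places C11 cis to the methyl ester carbon C16 as the later anti opening of the epoxide requires.

Step 15
Reactants: 19 15-tert-butyl 16-methyl (12Z)-1α-(triethylsilyloxy)cleroda-4(18),7,12-triene-15,16-dioate
Product: 20 tert-butyl (12Z)-16-hydroxy-1α-(triethylsilyloxy)cleroda-4(18),7,12-trien-15-oate
Conditions: i-Bu2AlH, CH2Cl2, −78 °C
Reagents that add atoms: none
Why: At low temperature i-Bu2AlH should reduce the conjugated methyl ester to the allylic alcohol and spare the bulky tert-butyl ester and the silyl ether (chemoselective ester reduction).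

Step 16
Reactants: 20 tert-butyl (12Z)-16-hydroxy-1α-(triethylsilyloxy)cleroda-4(18),7,12-trien-15-oate
Product: 21 tert-butyl (12R,13S)-12,13-epoxy-16-hydroxy-1α-(triethylsilyloxy)cleroda-4(18),7-dien-15-oate
Conditions: Ti(Oi-Pr)4 (20 mol %), L-(+)-diisopropyl tartrate (24 mol %), t-BuOOH, 4 Å molecular sieves, CH2Cl2, −20 °C
Reagents that add atoms: tert-butyl hydroperoxide, CC(C)(C)OO
Why: Sharpless asymmetric epoxidation acts only on the allylic alcohol, leaving the C7–C8 alkene and the C4 methylene, and the L-(+)-tartrate should set the (12R,13S)-epoxide by reagent control.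

Step 17
Reactants: 21 tert-butyl (12R,13S)-12,13-epoxy-16-hydroxy-1α-(triethylsilyloxy)cleroda-4(18),7-dien-15-oate; 22 tiglic acid
Product: 23 tert-butyl (12S,13S)-13,16-dihydroxy-12-tigloyloxy-1α-(triethylsilyloxy)cleroda-4(18),7-dien-15-oate
Conditions: Ti(Oi-Pr)4 (1.5 equiv), CH2Cl2, rt
Reagents that add atoms: none
Why: Titanium-mediated opening of the 2,3-epoxy alcohol by a carboxylic acid occurs within the chelated alkoxide at the epoxide carbon remote from the hydroxymethyl group, here C12, with inversion, which should install the 12S tiglate directly and leave the 13S tertiary alcohol.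

Step 18
Reactants: 23 tert-butyl (12S,13S)-13,16-dihydroxy-12-tigloyloxy-1α-(triethylsilyloxy)cleroda-4(18),7-dien-15-oate
Product: 26 (12S,13S)-1α,13-dihydroxy-12-tigloyloxycleroda-4(18),7-dien-15,16-olide, via persilylated silyl ester 24 (not isolated), via seco hydroxy acid 25 (not isolated)
Conditions: Me3SiOTf, 2,6-lutidine, CH2Cl2, 0 °C; then HF·pyridine, THF, 0 °C to rt
Reagents that add atoms: none
Why: Silyl triflate buffered with lutidine turns the tert-butyl ester into the silyl ester without protonating the alkenes, and fluoride then frees the acid and all hydroxyls so that the primary C16 alcohol closes the γ-lactone by intramolecular acyl substitution (ester cleavage followed by lactonisation).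

Step 19
Reactants: 26 (12S,13S)-1α,13-dihydroxy-12-tigloyloxycleroda-4(18),7-dien-15,16-olide; 22 tiglic acid
Product: 27 (12S,13S)-13-hydroxy-1α,12-bis(tigloyloxy)cleroda-4(18),7-dien-15,16-olide
Conditions: 2,4,6-trichlorobenzoyl chloride, Et3N, toluene, rt; then 26, DMAP, 40 °C
Reagents that add atoms: none
Why: Yamaguchi esterification through the mixed anhydride should acylate the hindered equatorial 1α-alcohol, whereas the tertiary C13 alcohol should not react.

Step 20
Reactants: 27 (12S,13S)-13-hydroxy-1α,12-bis(tigloyloxy)cleroda-4(18),7-dien-15,16-olide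
Product: 28 (12S,13S)-13-hydroxy-6-oxo-1α,12-bis(tigloyloxy)cleroda-4(18),7-dien-15,16-olide
Conditions: Rh2(cap)4 (cap = caprolactamate, 1 mol %), t-BuOOH, K2CO3, CH2Cl2, rt
Reagents that add atoms: tert-butyl hydroperoxide, CC(C)(C)OO
Why: Dirhodium-catalysed allylic oxidation with the hydroperoxide proceeds by peroxyl-radical hydrogen abstraction at the weakest allylic C–H, the ring C6 methylene of the trisubstituted alkene, and should give the conjugated 6-ketone, while the electron-poor tiglates and the C3 methylene beside the disubstituted C4 methylene should react more slowly.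

Step 21
Reactants: 28 (12S,13S)-13-hydroxy-6-oxo-1α,12-bis(tigloyloxy)cleroda-4(18),7-dien-15,16-olide
Product: 29 (12S,13S)-6β,13-dihydroxy-1α,12-bis(tigloyloxy)cleroda-4(18),7-dien-15,16-olide
Conditions: NaBH4, CeCl3·7H2O, MeOH, −78 °C
Reagents that add atoms: none
Why: Luche reduction adds hydride to the C6 carbonyl in 1,2 fashion from the α face, anti to the adjacent β-axial C19 methyl, which should give the equatorial 6β-alcohol and leave esters and lactone intact.

Step 22
Reactants: 29 (12S,13S)-6β,13-dihydroxy-1α,12-bis(tigloyloxy)cleroda-4(18),7-dien-15,16-olide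
Product: 31 (12S,13S)-6β,7α,13-trihydroxy-1α,12-bis(tigloyloxy)cleroda-4(18),8(17)-dien-15,16-olide, via C7 hydroperoxide 30 (not isolated)
Conditions: O2, hν, tetraphenylporphyrin (cat.), CH2Cl2, 0 °C; then PPh3
Reagents that add atoms: dioxygen, O=O
Why: In the Schenck ene reaction of the allylic alcohol singlet oxygen should bond to C7, the alkene carbon next to the carbinol, and take hydrogen from the C17 methyl because the carbinol hydrogen at C6 is not abstracted and C9 has none, which moves the alkene to C8–C17, and the phosphine reduces the hydroperoxide, whose C7 configuration is of no consequence.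

Step 23
Reactants: 31 (12S,13S)-6β,7α,13-trihydroxy-1α,12-bis(tigloyloxy)cleroda-4(18),8(17)-dien-15,16-olide
Product: 32 (12S,13S)-6β,13-dihydroxy-7-oxo-1α,12-bis(tigloyloxy)cleroda-4(18),8(17)-dien-15,16-olide (CNP0233387.2)
Conditions: MnO2 (activated), CH2Cl2, rt
Reagents that add atoms: none
Why: Activated MnO2 oxidises only the allylic C7 alcohol (selective allylic alcohol oxidation), so that the enone should form while the 6β- and 13-hydroxyls stay free.

Compound list
1 | (+)-sclareolide | CC1(C)CCC[C@@]2(C)[C@H]1CC[C@@]3(C)OC(=O)C[C@H]23 | starting material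
2 | 13,14,15,16-tetranorlabdane-8α,12-diol | CC1(C)CCC[C@@]2(C)[C@H]1CC[C@@](C)(O)[C@@H]2CCO | intermediate
3 | pivaloyl chloride | CC(C)(C)C(=O)Cl | starting material
4 | 8α-hydroxy-13,14,15,16-tetranorlabdan-12-yl pivalate | CC1(C)CCC[C@@]2(C)[C@H]1CC[C@@](C)(O)[C@@H]2CCOC(=O)C(C)(C)C | intermediate
5 | 13,14,15,16-tetranorlabd-8(9)-en-12-yl pivalate | CC1(C)CCC[C@@]2(C)[C@H]1CCC(C)=C2CCOC(=O)C(C)(C)C | intermediate
6 | 8α,9α-epoxy-13,14,15,16-tetranorlabdan-12-yl pivalate | CC1(C)CCC[C@@]2(C)[C@H]1CC[C@@]3(C)O[C@@]23CCOC(=O)C(C)(C)C | intermediate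
7 | 8α-hydroxy-13,14,15,16-tetranorclerod-4(18)-en-12-yl pivalate (19β-methyl on C5; 20β-methyl on C9; 10α-H; 17β-methyl on C8) | C=C1CCC[C@@H]2[C@]1(C)CC[C@@](C)(O)[C@@]2(C)CCOC(=O)C(C)(C)C | intermediate
8 | 13,14,15,16-tetranorclerod-4(18)-ene-8α,12-diol | C=C1CCC[C@@H]2[C@]1(C)CC[C@@](C)(O)[C@@]2(C)CCO | intermediate
9 | 8α-hydroxy-13,14,15,16-tetranorclerod-4(18)-en-12-yl nitrite | C=C1CCC[C@@H]2[C@]1(C)CC[C@@](C)(O)[C@@]2(C)CCON=O | intermediate
10 | 13,14,15,16-tetranorcleroda-1(10),4(18)-diene-8α,12-diol | C=C1CCC=C2[C@]1(C)CC[C@@](C)(O)[C@@]2(C)CCO | intermediate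
11 | 1α,10α-epoxy-13,14,15,16-tetranorclerod-4(18)-ene-8α,12-diol | C=C1CC[C@@H]2O[C@]23[C@]1(C)CC[C@@](C)(O)[C@@]3(C)CCO | intermediate
12 | 13,14,15,16-tetranorclerod-4(18)-ene-1α,8α,12-triol (10α-H) | C=C1CC[C@H](O)[C@@H]2[C@]1(C)CC[C@@](C)(O)[C@@]2(C)CCO | intermediate
13 | 1α,12-bis(triethylsilyloxy)-13,14,15,16-tetranorclerod-4(18)-en-8α-ol | C=C1CC[C@H](O[Si](CC)(CC)CC)[C@@H]2[C@]1(C)CC[C@@](C)(O)[C@@]2(C)CCO[Si](CC)(CC)CC | intermediate
14 | 1α,12-bis(triethylsilyloxy)-13,14,15,16-tetranorcleroda-4(18),7-diene | C=C1CC[C@H](O[Si](CC)(CC)CC)[C@@H]2[C@]1(C)CC=C(C)[C@@]2(C)CCO[Si](CC)(CC)CC | intermediate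
15 | 1α-(triethylsilyloxy)-13,14,15,16-tetranorcleroda-4(18),7-dien-12-al | C=C1CC[C@H](O[Si](CC)(CC)CC)[C@@H]2[C@]1(C)CC=C(C)[C@@]2(C)CC=O | intermediate
16 | methyl bis(2,2,2-trifluoroethyl)phosphonoacetate | COC(=O)CP(=O)(OCC(F)(F)F)OCC(F)(F)F | starting material
17 | tert-butyl bromoacetate | CC(C)(C)OC(=O)CBr | starting material
18 | 4-tert-butyl 1-methyl 2-[bis(2,2,2-trifluoroethoxy)phosphoryl]butanedioate | COC(=O)C(CC(=O)OC(C)(C)C)P(=O)(OCC(F)(F)F)OCC(F)(F)F | intermediate
19 | 15-tert-butyl 16-methyl (12Z)-1α-(triethylsilyloxy)cleroda-4(18),7,12-triene-15,16-dioate | C=C1CC[C@H](O[Si](CC)(CC)CC)[C@@H]2[C@]1(C)CC=C(C)[C@@]2(C)C/C=C(/CC(=O)OC(C)(C)C)C(=O)OC | intermediate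
20 | tert-butyl (12Z)-16-hydroxy-1α-(triethylsilyloxy)cleroda-4(18),7,12-trien-15-oate | C=C1CC[C@H](O[Si](CC)(CC)CC)[C@@H]2[C@]1(C)CC=C(C)[C@@]2(C)C/C=C(/CC(=O)OC(C)(C)C)CO | intermediate
21 | tert-butyl (12R,13S)-12,13-epoxy-16-hydroxy-1α-(triethylsilyloxy)cleroda-4(18),7-dien-15-oate | C=C1CC[C@H](O[Si](CC)(CC)CC)[C@@H]2[C@]1(C)CC=C(C)[C@@]2(C)C[C@H]1O[C@@]1(CC(=O)OC(C)(C)C)CO | intermediate
22 | tiglic acid, (E)-2-methylbut-2-enoic acid | C/C=C(\C)C(=O)O | starting material
23 | tert-butyl (12S,13S)-13,16-dihydroxy-12-tigloyloxy-1α-(triethylsilyloxy)cleroda-4(18),7-dien-15-oate | C=C1CC[C@H](O[Si](CC)(CC)CC)[C@@H]2[C@]1(C)CC=C(C)[C@@]2(C)C[C@H](OC(=O)/C(C)=C/C)[C@@](O)(CO)CC(=O)OC(C)(C)C | intermediate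
24 | trimethylsilyl (12S,13S)-12-tigloyloxy-1α-(triethylsilyloxy)-13,16-bis(trimethylsilyloxy)cleroda-4(18),7-dien-15-oate | C=C1CC[C@H](O[Si](CC)(CC)CC)[C@@H]2[C@]1(C)CC=C(C)[C@@]2(C)C[C@H](OC(=O)/C(C)=C/C)[C@@](O[Si](C)(C)C)(CO[Si](C)(C)C)CC(=O)O[Si](C)(C)C | intermediate
25 | (12S,13S)-1α,13,16-trihydroxy-12-tigloyloxycleroda-4(18),7-dien-15-oic acid | C=C1CC[C@H](O)[C@@H]2[C@]1(C)CC=C(C)[C@@]2(C)C[C@H](OC(=O)/C(C)=C/C)[C@@](O)(CO)CC(=O)O | intermediate
26 | (12S,13S)-1α,13-dihydroxy-12-tigloyloxycleroda-4(18),7-dien-15,16-olide | C=C1CC[C@H](O)[C@@H]2[C@]1(C)CC=C(C)[C@@]2(C)C[C@H](OC(=O)/C(C)=C/C)[C@@]1(O)COC(=O)C1 | intermediate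
27 | (12S,13S)-13-hydroxy-1α,12-bis(tigloyloxy)cleroda-4(18),7-dien-15,16-olide | C=C1CC[C@H](OC(=O)/C(C)=C/C)[C@@H]2[C@]1(C)CC=C(C)[C@@]2(C)C[C@H](OC(=O)/C(C)=C/C)[C@@]1(O)COC(=O)C1 | intermediate
28 | (12S,13S)-13-hydroxy-6-oxo-1α,12-bis(tigloyloxy)cleroda-4(18),7-dien-15,16-olide | C=C1CC[C@H](OC(=O)/C(C)=C/C)[C@@H]2[C@]1(C)C(=O)C=C(C)[C@@]2(C)C[C@H](OC(=O)/C(C)=C/C)[C@@]1(O)COC(=O)C1 | intermediate
29 | (12S,13S)-6β,13-dihydroxy-1α,12-bis(tigloyloxy)cleroda-4(18),7-dien-15,16-olide | C=C1CC[C@H](OC(=O)/C(C)=C/C)[C@@H]2[C@]1(C)[C@H](O)C=C(C)[C@@]2(C)C[C@H](OC(=O)/C(C)=C/C)[C@@]1(O)COC(=O)C1 | intermediate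
30 | (12S,13S)-7α-hydroperoxy-6β,13-dihydroxy-1α,12-bis(tigloyloxy)cleroda-4(18),8(17)-dien-15,16-olide | C=C1CC[C@H](OC(=O)/C(C)=C/C)[C@@H]2[C@]1(C)[C@H](O)[C@@H](OO)C(=C)[C@@]2(C)C[C@H](OC(=O)/C(C)=C/C)[C@@]1(O)COC(=O)C1 | intermediate
31 | (12S,13S)-6β,7α,13-trihydroxy-1α,12-bis(tigloyloxy)cleroda-4(18),8(17)-dien-15,16-olide | C=C1CC[C@H](OC(=O)/C(C)=C/C)[C@@H]2[C@]1(C)[C@H](O)[C@@H](O)C(=C)[C@@]2(C)C[C@H](OC(=O)/C(C)=C/C)[C@@]1(O)COC(=O)C1 | intermediate
32 | (1S,5S,6S,9S,10S,12S,13S)-6β,13-dihydroxy-7-oxo-1α,12-bis(tigloyloxy)cleroda-4(18),8(17)-dien-15,16-olide (CNP0233387.2) | C=C1CC[C@H](OC(=O)/C(C)=C/C)[C@@H]2[C@]1(C)[C@H](O)C(=O)C(=C)[C@@]2(C)C[C@H](OC(=O)/C(C)=C/C)[C@@]1(O)COC(=O)C1 | target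

Total step count: 23. Longest linear sequence: 22 steps (steps 1–12 and 14–23; step 13 is a one-step branch).

Steps most likely to fail

1. Step 5 (key step). The process at risk is the terminal deprotonation: the C4 cation may lose a proton from C3 and give the endocyclic alkene, or the cascade may pause and re-enter, so that the C4 methylene is not the product collected. The fallback corrects the alkene afterwards with established reactions, and it relies on the same cascade reaching the C4 cation. Starting from 6, the Lewis-acid treatment is allowed to warm until proton loss is thermodynamically controlled, and the C3–C4 alkene 8α-hydroxy-13,14,15,16-tetranorclerod-3-en-12-yl pivalate F1 is taken on. SeO2 with t-BuOOH in CH2Cl2 should oxidise the C18 methyl, the only hydrogen-bearing position on the more substituted alkene carbon, to the primary allylic alcohol 8α,18-dihydroxy-13,14,15,16-tetranorclerod-3-en-12-yl pivalate F2. Mitsunobu reaction of F2 with 2-nitrobenzenesulfonylhydrazide (PPh3, diethyl azodicarboxylate, THF, −30 °C to rt) and loss of N2 from the allylic diazene moves the alkene to C4–C18 with hydrogen delivery to C3 and returns to 7.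

2. Step 7. The process at risk is over-oxidation of the hindered tertiary C10 radical to the cation, followed by capture by the C12 hydroxyl as a cyclic ether, or recombination of the radical with nitric oxide, in place of elimination. The fallback transfers a sulfur group to C10 and eliminates thermally. From 8, PhSCl and Et3N at −78 °C should give the C12 benzenesulfenate 8α-hydroxy-13,14,15,16-tetranorclerod-4(18)-en-12-yl benzenesulfenate F3. Photolysis with (Bu3Sn)2 (cat.) in benzene effects 1,5-hydrogen transfer and phenylthio group transfer to give 10α-(phenylthio)-13,14,15,16-tetranorclerod-4(18)-ene-8α,12-diol F4. One equivalent of mCPBA at −78 °C gives the sulfoxide 10α-(phenylsulfinyl)-13,14,15,16-tetranorclerod-4(18)-ene-8α,12-diol F5, and thermal syn elimination (toluene, 100 °C), possible only toward C1, returns to 10.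

3. Step 17. The process at risk is loss of regiocontrol in the epoxide opening (ionisation at the tertiary C13) or migration of the tiglate from O12 to the primary O16 on the titanium alkoxide. The fallback blocks O16 and opens the epoxide by plain SN2 substitution. From 21, t-BuMe2SiCl and imidazole give tert-butyl (12R,13S)-16-(tert-butyldimethylsilyloxy)-12,13-epoxy-1α-(triethylsilyloxy)cleroda-4(18),7-dien-15-oate F6. Cesium tiglate (from 22 and Cs2CO3) in DMF at 80 °C should attack the secondary C12 with inversion to give tert-butyl (12S,13S)-16-(tert-butyldimethylsilyloxy)-13-hydroxy-12-tigloyloxy-1α-(triethylsilyloxy)cleroda-4(18),7-dien-15-oate F7. Me3SiOTf with 2,6-lutidine and then HF·pyridine, as in step 18, pass through the silyl ester trimethylsilyl (12S,13S)-16-(tert-butyldimethylsilyloxy)-12-tigloyloxy-1α-(triethylsilyloxy)-13-(trimethylsilyloxy)cleroda-4(18),7-dien-15-oate F8, remove all silyl groups and the tert-butyl ester, and rejoin the route at the seco acid 25 and hence 26.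

Further compounds
F1 | step 5 | 8α-hydroxy-13,14,15,16-tetranorclerod-3-en-12-yl pivalate | CC1=CCC[C@@H]2[C@]1(C)CC[C@@](C)(O)[C@@]2(C)CCOC(=O)C(C)(C)C
F2 | step 5 | 8α,18-dihydroxy-13,14,15,16-tetranorclerod-3-en-12-yl pivalate | OCC1=CCC[C@@H]2[C@]1(C)CC[C@@](C)(O)[C@@]2(C)CCOC(=O)C(C)(C)C
F3 | step 7 | 8α-hydroxy-13,14,15,16-tetranorclerod-4(18)-en-12-yl benzenesulfenate | C=C1CCC[C@@H]2[C@]1(C)CC[C@@](C)(O)[C@@]2(C)CCOSc1ccccc1
F4 | step 7 | 10α-(phenylthio)-13,14,15,16-tetranorclerod-4(18)-ene-8α,12-diol | C=C1CCC[C@]2(Sc3ccccc3)[C@]1(C)CC[C@@](C)(O)[C@@]2(C)CCO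
F5 | step 7 | 10α-(phenylsulfinyl)-13,14,15,16-tetranorclerod-4(18)-ene-8α,12-diol | C=C1CCC[C@]2([S+]([O-])c3ccccc3)[C@]1(C)CC[C@@](C)(O)[C@@]2(C)CCO
F6 | step 17 | tert-butyl (12R,13S)-16-(tert-butyldimethylsilyloxy)-12,13-epoxy-1α-(triethylsilyloxy)cleroda-4(18),7-dien-15-oate | C=C1CC[C@H](O[Si](CC)(CC)CC)[C@@H]2[C@]1(C)CC=C(C)[C@@]2(C)C[C@H]1O[C@@]1(CC(=O)OC(C)(C)C)CO[Si](C)(C)C(C)(C)C
F7 | step 17 | tert-butyl (12S,13S)-16-(tert-butyldimethylsilyloxy)-13-hydroxy-12-tigloyloxy-1α-(triethylsilyloxy)cleroda-4(18),7-dien-15-oate | C=C1CC[C@H](O[Si](CC)(CC)CC)[C@@H]2[C@]1(C)CC=C(C)[C@@]2(C)C[C@H](OC(=O)/C(C)=C/C)[C@@](O)(CO[Si](C)(C)C(C)(C)C)CC(=O)OC(C)(C)C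
F8 | step 17 | trimethylsilyl (12S,13S)-16-(tert-butyldimethylsilyloxy)-12-tigloyloxy-1α-(triethylsilyloxy)-13-(trimethylsilyloxy)cleroda-4(18),7-dien-15-oate | C=C1CC[C@H](O[Si](CC)(CC)CC)[C@@H]2[C@]1(C)CC=C(C)[C@@]2(C)C[C@H](OC(=O)/C(C)=C/C)[C@@](O[Si](C)(C)C)(CO[Si](C)(C)C(C)(C)C)CC(=O)O[Si](C)(C)C
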